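The pyran ring C is cut at O1–C8a, C4–C4a and O1–C2. The feature exploited is that O1 and C4 sit on adjacent carbons of ring A (C8a and C4a) directly beside the C5 methoxy group, the addition pattern of a 3-methoxyaryne, while O1–C2–C3(ring B)–C4 is a 2-arylacrolein. One fluoride-triggered operation joins both halves: carbonyl [2+2] addition to the aryne, benzoxete opening and oxa-6π closure build the pyran ring as the isoflav-3-ene. The precursors are an o-silylaryl triflate carrying both methoxy groups and the prenyl chain, and the MOM-protected chromenyl acrolein. Asymmetric hydrogenation then sets C3.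

Key step: step 12

Remark: isoflavan numbering is used (O1, C2, C3, C4, C4a, C5–C8, C8a; ring B primed); which antipode of the N,P ligand in step 13 gives (3R) is assumed to be settled on first use, both antipodes being available, and the step is written for the one that gives (3R).

Step 1
Reactants: 1 3,5-dimethoxyphenol
Product: 2 triisopropyl(3,5-dimethoxyphenoxy)silane
Conditions: TIPSCl, imidazole, DMF, rt
Reagents that add atoms: triisopropylsilyl chloride, CC(C)[Si](Cl)(C(C)C)C(C)C
Why: Routine O-silylation of a phenol; the bulky, weakly coordinating TIPS ether shields C2/C6 so that the following metalation should go to C4.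

Step 2
Reactants: 2 triisopropyl(3,5-dimethoxyphenoxy)silane; 3 prenyl bromide (1-bromo-3-methylbut-2-ene)
Product: 5 triisopropyl[3,5-dimethoxy-4-(3-methylbut-2-en-1-yl)phenoxy]silane, via aryllithium 4 (not isolated)
Conditions: n-BuLi, THF, 0 °C → rt; then CuBr·SMe2 (20 mol%), 3, −78 °C → rt
Reagents that add atoms: none
Why: Directed ortho-metalation at the only carbon flanked by two cooperating methoxy donors, then copper-catalysed SN2 allylation of the aryllithium at the primary carbon of prenyl bromide.

Step 3
Reactants: 5 triisopropyl[3,5-dimethoxy-4-(3-methylbut-2-en-1-yl)phenoxy]silane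
Product: 6 3,5-dimethoxy-4-(3-methylbut-2-en-1-yl)phenol
Conditions: TBAF, THF, 0 °C
Reagents that add atoms: none
Why: Fluoride-induced cleavage of an aryl silyl ether (desilylation); nothing else in the molecule is fluoride-sensitive.

Step 4
Reactants: 6 3,5-dimethoxy-4-(3-methylbut-2-en-1-yl)phenol
Product: 7 2-bromo-3,5-dimethoxy-4-(3-methylbut-2-en-1-yl)phenol
Conditions: NBS (1.0 equiv), CH2Cl2, −78 °C
Reagents that add atoms: N-bromosuccinimide, O=C1CCC(=O)N1Br
Why: Electrophilic aromatic bromination ortho to the hydroxyl group; C2 and C6 are equivalent, the para position is blocked, and the trioxygenated ring should react far faster at low temperature than the trisubstituted alkene.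

Step 5
Reactants: 7 2-bromo-3,5-dimethoxy-4-(3-methylbut-2-en-1-yl)phenol
Product: 10 3,5-dimethoxy-4-(3-methylbut-2-en-1-yl)-2-(trimethylsilyl)phenyl trifluoromethanesulfonate, via aryl trimethylsilyl ether 8 (not isolated), via lithium 2-silylphenoxide 9 (not isolated)
Conditions: HMDS, THF, 65 °C, then evaporation; n-BuLi, THF, −78 °C; Tf2O, −78 °C → rt
Reagents that add atoms: hexamethyldisilazane, C[Si](C)(C)N[Si](C)(C)C; trifluoromethanesulfonic anhydride, O=S(=O)(OS(=O)(=O)C(F)(F)F)C(F)(F)F
Why: O-silylation, bromine–lithium exchange and 1,3 O→C silyl shift (retro-Brook rearrangement) give the ortho-silyl phenoxide, which is triflated in the same flask, the standard entry to o-silylaryl triflates; the prenyl group is inert to n-BuLi at −78 °C.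

Step 6
Reactants: 11 2,4-dihydroxybenzaldehyde
Product: 12 2-hydroxy-4-(methoxymethoxy)benzaldehyde
Conditions: MOMCl (1.05 equiv), K2CO3, acetone, 0 °C → rt
Reagents that add atoms: chloromethyl methyl ether, COCCl
Why: Williamson-type O-alkylation that should be selective for the more acidic 4-OH, because the 2-OH is held in a hydrogen bond to the aldehyde.

Step 7
Reactants: 12 2-hydroxy-4-(methoxymethoxy)benzaldehyde; 13 3-chloro-3-methylbut-1-yne
Product: 14 4-(methoxymethoxy)-2-[(2-methylbut-3-yn-2-yl)oxy]benzaldehyde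
Conditions: K2CO3, KI, CuI (cat.), DMF, 60 °C
Reagents that add atoms: none
Why: Copper-assisted O-alkylation of the phenoxide with a tertiary propargylic chloride, the usual preparation of aryl 1,1-dimethylpropargyl ethers, run below the temperature at which the ether rearranges.

Step 8
Reactants: 14 4-(methoxymethoxy)-2-[(2-methylbut-3-yn-2-yl)oxy]benzaldehyde
Product: 15 5-(methoxymethoxy)-2,2-dimethyl-2H-chromene-8-carbaldehyde
Conditions: N,N-diethylaniline, 180 °C
Reagents that add atoms: none
Why: Aromatic propargyl Claisen rearrangement to C3, the only free ortho position, followed by enolisation, 1,5-hydrogen shift and oxa-6π electrocyclisation, the established thermal route to 2,2-dimethyl-2H-chromenes.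

Step 9
Reactants: 15 5-(methoxymethoxy)-2,2-dimethyl-2H-chromene-8-carbaldehyde
Product: 16 5-(methoxymethoxy)-2,2-dimethyl-8-(oxiran-2-yl)-2H-chromene (racemic)
Conditions: Me3S+ I−, KOtBu, DMSO/THF, 0 °C → rt
Reagents that add atoms: trimethylsulfonium iodide, C[S+](C)C.[I-]
Why: Corey–Chaykovsky epoxidation of a non-enolisable aldehyde under basic conditions that spare the MOM ether; the stereocentre is formed racemic and is erased in the next step.

Step 10
Reactants: 16 5-(methoxymethoxy)-2,2-dimethyl-8-(oxiran-2-yl)-2H-chromene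
Product: 17 2-[5-(methoxymethoxy)-2,2-dimethyl-2H-chromen-8-yl]acetaldehyde
Conditions: InCl3 (10 mol%), THF, rt; crude product used directly
Reagents that add atoms: none
Why: Meinwald rearrangement: the mild Lewis acid opens the epoxide at the benzylic carbon (cation stabilised by the ortho and para oxygens) and a 1,2-hydride shift gives the arylacetaldehyde without protic acid, so the MOM ether should survive.

Step 11
Reactants: 17 2-[5-(methoxymethoxy)-2,2-dimethyl-2H-chromen-8-yl]acetaldehyde
Product: 19 2-[5-(methoxymethoxy)-2,2-dimethyl-2H-chromen-8-yl]prop-2-enal, via Mannich base 18 (not isolated)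
Conditions: Me2N=CH2+ I−, Et3N, CH2Cl2, rt; kept cold in solution and used at once
Reagents that add atoms: N,N-dimethylmethyleneiminium iodide (Eschenmoser's salt), C=[N+](C)C.[I-]
Why: Mannich aminomethylation of the aldehyde followed by E1cB loss of dimethylamine, the standard α-methylenation of arylacetaldehydes to 2-arylacroleins.

Step 12
Reactants: 10 3,5-dimethoxy-4-(3-methylbut-2-en-1-yl)-2-(trimethylsilyl)phenyl trifluoromethanesulfonate; 19 2-[5-(methoxymethoxy)-2,2-dimethyl-2H-chromen-8-yl]prop-2-enal
Product: 23 5,7-dimethoxy-3-[5-(methoxymethoxy)-2,2-dimethyl-2H-chromen-8-yl]-6-(3-methylbut-2-en-1-yl)-2H-chromene, via aryne 20 (not isolated), via benzoxete 21 (not isolated), via vinyl o-quinone methide 22 (not isolated)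
Conditions: CsF (3 equiv), MeCN, rt → 40 °C, 10 (1.5 equiv) added slowly to 19
Reagents that add atoms: none
Why: Fluoride attack on silicon and loss of triflate give aryne 20; the aldehyde oxygen of 19 adds to the aryne carbon remote from the flanking methoxy group (future C8a) and the aryl anion formed next to that methoxy group closes on the carbonyl carbon (C4–C4a), a formal [2+2] addition giving benzoxete 21. Four-electron ring opening of 21 gives vinyl o-quinone methide 22, whose Z isomer closes by thermal disrotatory oxa-6π electrocyclisation (oxygen to the acrolein CH2, O1–C2), forming the six-membered pyran ring and restoring the aromaticity of ring A. The closest known reaction type is the fluoride-mediated annulation of arynes with α,β-unsaturated aldehydes to 2H-chromenes. No stereocentre is created. The selectivity needed is the regiochemistry of addition to the unsymmetrical aryne, secured by the inductively withdrawing methoxy group beside the triple bond, which polarises the aryne so that nucleophiles attack the distal carbon and C4 ends up beside the C5 methoxy group. Carbonyl addition should outrun alkene pathways because the enal C=C is electron-poor, the chromene alkene has no allylic hydrogen for an ene reaction, and slow addition keeps the aryne dilute so that the quinone methide cyclises before a second aryne can trap it.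

Step 13
Reactants: 23 5,7-dimethoxy-3-[5-(methoxymethoxy)-2,2-dimethyl-2H-chromen-8-yl]-6-(3-methylbut-2-en-1-yl)-2H-chromene
Product: 24 (3R)-5,7-dimethoxy-3-[5-(methoxymethoxy)-2,2-dimethyl-2H-chromen-8-yl]-6-(3-methylbut-2-en-1-yl)-3,4-dihydro-2H-chromene
Conditions: [Ir(cod)(tBu-PHOX)]BArF (2 mol%, ligand antipode giving 3R), H2 (5 bar), CH2Cl2, rt, stopped after uptake of 1 equiv H2
Reagents that add atoms: none
Why: Iridium–N,P-catalysed asymmetric hydrogenation of an unfunctionalised trisubstituted aryl alkene, a reaction type established for MOM-protected 3-aryl-2H-chromenes; the C3 stereocentre is set by catalyst-controlled delivery of hydrogen to one face of C3=C4, and chemoselectivity rests on phosphinooxazoline catalysts needing an aryl-conjugated alkene for high activity, so the trialkyl-substituted prenyl alkene and the chromene alkene next to a quaternary carbon should react more slowly at low pressure and limited hydrogen uptake.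

Step 14
Reactants: 24 (3R)-5,7-dimethoxy-3-[5-(methoxymethoxy)-2,2-dimethyl-2H-chromen-8-yl]-6-(3-methylbut-2-en-1-yl)-3,4-dihydro-2H-chromene
Product: 25 kanzonol I, 8-[(3R)-5,7-dimethoxy-6-(3-methylbut-2-en-1-yl)-3,4-dihydro-2H-chromen-3-yl]-2,2-dimethyl-2H-chromen-5-ol
Conditions: HCl (ca. 1 M in MeOH), MeOH/THF, rt → 40 °C
Reagents that add atoms: none
Why: Acid-catalysed acetal exchange removes the aryl MOM ether; the prenyl group lies between two methoxy groups and cannot cyclise onto a phenol, the chromene tolerates dilute methanolic acid, and the C3 stereocentre has no pathway for epimerisation under these conditions.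

Compound list
1 | 3,5-dimethoxyphenol | COc1cc(O)cc(OC)c1 | starting material
2 | triisopropyl(3,5-dimethoxyphenoxy)silane | COc1cc(OC)cc(O[Si](C(C)C)(C(C)C)C(C)C)c1 | intermediate
3 | prenyl bromide (1-bromo-3-methylbut-2-ene) | CC(C)=CCBr | starting material
4 | [2,6-dimethoxy-4-(triisopropylsilyloxy)phenyl]lithium | [Li]c1c(OC)cc(O[Si](C(C)C)(C(C)C)C(C)C)cc1OC | intermediate
5 | triisopropyl[3,5-dimethoxy-4-(3-methylbut-2-en-1-yl)phenoxy]silane | COc1cc(O[Si](C(C)C)(C(C)C)C(C)C)cc(OC)c1CC=C(C)C | intermediate
6 | 3,5-dimethoxy-4-(3-methylbut-2-en-1-yl)phenol | COc1cc(O)cc(OC)c1CC=C(C)C | intermediate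
7 | 2-bromo-3,5-dimethoxy-4-(3-methylbut-2-en-1-yl)phenol | COc1cc(O)c(Br)c(OC)c1CC=C(C)C | intermediate
8 | [2-bromo-3,5-dimethoxy-4-(3-methylbut-2-en-1-yl)phenoxy]trimethylsilane | COc1cc(O[Si](C)(C)C)c(Br)c(OC)c1CC=C(C)C | intermediate
9 | lithium 3,5-dimethoxy-4-(3-methylbut-2-en-1-yl)-2-(trimethylsilyl)phenoxide | [Li+].COc1cc([O-])c([Si](C)(C)C)c(OC)c1CC=C(C)C | intermediate
10 | 3,5-dimethoxy-4-(3-methylbut-2-en-1-yl)-2-(trimethylsilyl)phenyl trifluoromethanesulfonate | COc1cc(OS(=O)(=O)C(F)(F)F)c([Si](C)(C)C)c(OC)c1CC=C(C)C | intermediate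
11 | 2,4-dihydroxybenzaldehyde | O=Cc1ccc(O)cc1O | starting material
12 | 2-hydroxy-4-(methoxymethoxy)benzaldehyde | COCOc1ccc(C=O)c(O)c1 | intermediate
13 | 3-chloro-3-methylbut-1-yne | CC(C)(Cl)C#C | starting material
14 | 4-(methoxymethoxy)-2-[(2-methylbut-3-yn-2-yl)oxy]benzaldehyde | COCOc1ccc(C=O)c(OC(C)(C)C#C)c1 | intermediate
15 | 5-(methoxymethoxy)-2,2-dimethyl-2H-chromene-8-carbaldehyde | COCOc1ccc(C=O)c2c1C=CC(C)(C)O2 | intermediate
16 | 5-(methoxymethoxy)-2,2-dimethyl-8-(oxiran-2-yl)-2H-chromene (racemic) | COCOc1ccc(C2CO2)c2c1C=CC(C)(C)O2 | intermediate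
17 | 2-[5-(methoxymethoxy)-2,2-dimethyl-2H-chromen-8-yl]acetaldehyde | COCOc1ccc(CC=O)c2c1C=CC(C)(C)O2 | intermediate
18 | 3-(dimethylamino)-2-[5-(methoxymethoxy)-2,2-dimethyl-2H-chromen-8-yl]propanal (racemic Mannich base) | CN(C)CC(C=O)c1ccc(OCOC)c2c1OC(C)(C)C=C2 | intermediate
19 | 2-[5-(methoxymethoxy)-2,2-dimethyl-2H-chromen-8-yl]prop-2-enal | C=C(C=O)c1ccc(OCOC)c2c1OC(C)(C)C=C2 | intermediate
20 | 3,5-dimethoxy-4-(3-methylbut-2-en-1-yl)benzyne (1,2-didehydro) | COC1=C(CC=C(C)C)C(OC)=CC#C1 | intermediate
21 | 3,5-dimethoxy-2-{1-[5-(methoxymethoxy)-2,2-dimethyl-2H-chromen-8-yl]ethenyl}-4-(3-methylbut-2-en-1-yl)-2H-benzo[b]oxete (racemic) | C=C(c1ccc(OCOC)c2c1OC(C)(C)C=C2)C1Oc2cc(OC)c(CC=C(C)C)c(OC)c21 | intermediate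
22 | vinyl o-quinone methide, 3,5-dimethoxy-6-{2-[5-(methoxymethoxy)-2,2-dimethyl-2H-chromen-8-yl]prop-2-en-1-ylidene}-4-(3-methylbut-2-en-1-yl)cyclohexa-2,4-dien-1-one | O=C1C=C(OC)C(CC=C(C)C)=C(OC)C1=CC(=C)c1ccc(OCOC)c2c1OC(C)(C)C=C2 | intermediate
23 | 5,7-dimethoxy-3-[5-(methoxymethoxy)-2,2-dimethyl-2H-chromen-8-yl]-6-(3-methylbut-2-en-1-yl)-2H-chromene | COc1cc2c(c(OC)c1CC=C(C)C)C=C(c1ccc(OCOC)c3c1OC(C)(C)C=C3)CO2 | intermediate
24 | (3R)-5,7-dimethoxy-3-[5-(methoxymethoxy)-2,2-dimethyl-2H-chromen-8-yl]-6-(3-methylbut-2-en-1-yl)-3,4-dihydro-2H-chromene | COc1cc2c(c(OC)c1CC=C(C)C)C[C@H](c1ccc(OCOC)c3c1OC(C)(C)C=C3)CO2 | intermediate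
25 | kanzonol I, 8-[(3R)-5,7-dimethoxy-6-(3-methylbut-2-en-1-yl)-3,4-dihydro-2H-chromen-3-yl]-2,2-dimethyl-2H-chromen-5-ol | COc1cc2c(c(OC)c1CC=C(C)C)C[C@H](c1ccc(O)c3c1OC(C)(C)C=C3)CO2 | target

Total step count: 14 (steps 1–5 to the aryne precursor, steps 6–11 to the acrolein, steps 12–14 common).
Longest linear sequence: 9 steps, from 11 through steps 6–14 to 25.

Steps most likely to fail

Step 12. The acrolein may oligomerise under fluoride before it meets the aryne, the quinone methide may be intercepted by a second aryne before it cyclises, or regiocontrol of the aryne addition may erode. The fallback sets out from phenol 6 and acrolein 19 and returns to the route at 23. The two are heated with phenylboronic acid and acetic acid in toluene with removal of water. The ortho carbon of the phenol adds to the aldehyde carbon inside an aryl boronate, giving 5,7-dimethoxy-4-{1-[5-(methoxymethoxy)-2,2-dimethyl-2H-chromen-8-yl]ethenyl}-6-(3-methylbut-2-en-1-yl)-2-phenyl-4H-1,3,2-benzodioxaborinine F1. On further heating this loses the boron unit to give the same quinone methide 22, which closes to 23. The ring is thus built from the nucleophilic phenol instead of the electrophilic aryne, and the two equivalent ortho positions of 6 leave no regiochemical question.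

Step 13. Chemoselectivity may be lost through competing reduction of the prenyl or chromene alkene, or facial selectivity may be poor. The fallback sets out from acrolein 19 and bromophenol 7 and returns at 24; it needs no alkene hydrogenation.
- Luche reduction of 19 (NaBH4, CeCl3, MeOH) should give 2-[5-(methoxymethoxy)-2,2-dimethyl-2H-chromen-8-yl]prop-2-en-1-ol F2.
- Mitsunobu etherification of F2 with 7 (PPh3, DIAD) should give 8-{3-[2-bromo-3,5-dimethoxy-4-(3-methylbut-2-en-1-yl)phenoxy]prop-1-en-2-yl}-5-(methoxymethoxy)-2,2-dimethyl-2H-chromene F3.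
- Cobalt-catalysed enantioselective anti-Markovnikov hydroboration of the 1,1-disubstituted aryl alkene with pinacolborane (chiral iminopyridine-oxazoline ligand) should set C3 and give 2-{(2R)-3-[2-bromo-3,5-dimethoxy-4-(3-methylbut-2-en-1-yl)phenoxy]-2-[5-(methoxymethoxy)-2,2-dimethyl-2H-chromen-8-yl]propyl}-4,4,5,5-tetramethyl-1,3,2-dioxaborolane F4. A hydride pathway is chosen so that no β-aryloxy elimination can occur, and the internal alkenes are much less reactive than the terminal one.
- Intramolecular B-alkyl Suzuki–Miyaura coupling (Pd(OAc)2, RuPhos, K3PO4, toluene/water) then closes C4–C4a to give 24.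

Step 10. The electron-rich epoxide or the arylacetaldehyde may oligomerise, or the MOM ether may be lost under Lewis acid. The fallback sets out from aldehyde 15 and returns at 17.
- Wittig methylenation (Ph3P=CH2) should give 8-ethenyl-5-(methoxymethoxy)-2,2-dimethyl-2H-chromene F5.
- Hydroboration with 9-BBN, selective for the terminal alkene, and oxidation with NaOH/H2O2 should give 2-[5-(methoxymethoxy)-2,2-dimethyl-2H-chromen-8-yl]ethan-1-ol F6.
- Dess–Martin oxidation then gives 17.

Further compounds
F1 | step 12 | 5,7-dimethoxy-4-{1-[5-(methoxymethoxy)-2,2-dimethyl-2H-chromen-8-yl]ethenyl}-6-(3-methylbut-2-en-1-yl)-2-phenyl-4H-1,3,2-benzodioxaborinine | C=C(c1ccc(OCOC)c2c1OC(C)(C)C=C2)C1OB(c2ccccc2)Oc2cc(OC)c(CC=C(C)C)c(OC)c21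
F2 | step 13 | 2-[5-(methoxymethoxy)-2,2-dimethyl-2H-chromen-8-yl]prop-2-en-1-ol | C=C(CO)c1ccc(OCOC)c2c1OC(C)(C)C=C2
F3 | step 13 | 8-{3-[2-bromo-3,5-dimethoxy-4-(3-methylbut-2-en-1-yl)phenoxy]prop-1-en-2-yl}-5-(methoxymethoxy)-2,2-dimethyl-2H-chromene | COc1cc(OCC(=C)c2ccc(OCOC)c3c2OC(C)(C)C=C3)c(Br)c(OC)c1CC=C(C)C
F4 | step 13 | 2-{(2R)-3-[2-bromo-3,5-dimethoxy-4-(3-methylbut-2-en-1-yl)phenoxy]-2-[5-(methoxymethoxy)-2,2-dimethyl-2H-chromen-8-yl]propyl}-4,4,5,5-tetramethyl-1,3,2-dioxaborolane | COc1cc(OC[C@H](CB2OC(C)(C)C(C)(C)O2)c2ccc(OCOC)c3c2OC(C)(C)C=C3)c(Br)c(OC)c1CC=C(C)C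
F5 | step 10 | 8-ethenyl-5-(methoxymethoxy)-2,2-dimethyl-2H-chromene | C=Cc1ccc(OCOC)c2c1OC(C)(C)C=C2
F6 | step 10 | 2-[5-(methoxymethoxy)-2,2-dimethyl-2H-chromen-8-yl]ethan-1-ol | OCCc1ccc(OCOC)c2c1OC(C)(C)C=C2
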